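**Strategy**

Everything rests on undoing the guaiane ring fusion: the C1–C5 bond is disconnected and C5–C10 reconnected, which turns the hydroazulene into a eudesmane. The feature used is the 4-methylcyclopentenone (ring atoms C1 to C5, ketone at C3, C4=C5) fused through C1 and C5 to the seven-membered ring (C1, C5 to C10) with a tertiary C10; a decalin 1,4-dien-3-one gives exactly this pattern on irradiation in acid. One photochemical operation forms C1–C5, breaks C5–C10, puts oxygen on C10 and so creates both rings. The precursor is an 11-acetoxy-6β,8β-bis(silyloxy)eudesma-1,4-dien-3-one with C6, C7 and C8 already set on ring B, made from (+)-dihydrocarvone and ethyl vinyl ketone.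

Key step: step 12

Assumption: the target is read as 1α-OH, 6β-OH, 7αH (C11 side chain β), 8β-angeloyloxy, 10αH (10β-methyl); bicyclic precursors carry eudesmane numbering, rearranged compounds guaiane numbering.

Remarks on the design:
- Atom-by-atom checking shows that dienone 19 and its photoproduct have the 6β, 7β (side chain), 8β pattern of the target, and that the photoproduct has 1αH and 10α-oxygen. No structural correction is needed; C1 and C10 are reset in steps 13 and 14.
- The annulation is run through a chiral imine, because plain base-mediated annulation of dihydrocarvone favours the 10-epi series.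
- The irradiation is run in anhydrous acetic acid. This spares the C8 triethylsilyl ether from aqueous acid and leaves an acetate on C10, which is the leaving group for step 13.
- C7 is made trigonal in step 3 and reset in step 10; from step 3 on, C10 carries the stereochemical information.

**Route**

Step 1
Reactants: 1 (+)-dihydrocarvone; 2 ethyl vinyl ketone; 3 (R)-1-phenylethylamine
Product: 7 (+)-α-cyperone [eudesma-4,11-dien-3-one; 7β-isopropenyl; 10β-methyl], via dihydrocarvone imine 4 (not isolated), via Michael adduct imine 5 (not isolated), via diketone 6 (not isolated)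
Conditions: 3, PhMe, reflux (Dean–Stark); 2, THF, 40 °C; aq. AcOH, rt; NaOMe (cat.), MeOH, reflux
Reagents that add atoms: none
Why: Chiral-imine Michael addition followed by Robinson annulation: the more substituted secondary enamine tautomer of 4 should add to 2 on the face anti to the phenyl group of the (R)-auxiliary, setting the quaternary C10 with its methyl cis to the C7 isopropenyl group (10β), after which hydrolysis and aldol condensation close ring A; C2 of 1 is erased in the enamine, so the commercial epimer mixture can be used, and any 10-epimer is a separable diastereomer.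

Step 2
Reactants: 7 (+)-α-cyperone
Product: 8 (+)-carissone [11-hydroxyeudesm-4-en-3-one]
Conditions: Co(acac)2 (cat.), PhSiH3, O2 (1 atm), THF, rt
Reagents that add atoms: dioxygen, O=O
Why: Mukaiyama hydration: hydrogen-atom transfer from the cobalt hydride to the electron-rich 1,1-disubstituted alkene gives the tertiary C11 radical, which is trapped by O2 (Markovnikov), while the tetrasubstituted enone is too hindered and electron-poor to react; no stereocenter is formed.

Step 3
Reactants: 8 (+)-carissone
Product: 9 11-hydroxyeudesma-4,6-dien-3-one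
Conditions: chloranil, t-BuOH, reflux
Reagents that add atoms: none
Why: Quinone dehydrogenation of a 4-en-3-one through its 3,5-dienol with hydride loss from the allylic tertiary C7–H is the standard entry to linear 4,6-dien-3-ones; C7 becomes trigonal here.

Step 4
Reactants: 9 11-hydroxyeudesma-4,6-dien-3-one
Product: 10 11-hydroxyeudesma-1,4,6-trien-3-one
Conditions: DDQ, dioxane, reflux
Reagents that add atoms: none
Why: DDQ dehydrogenation under neutral conditions removes the C1 and C2 hydrogens through the C2 enol, as is usual for 4,6-dien-3-ones, and gives the cross-conjugated trienone in which C10 is the only stereocenter and ring A can no longer enolise towards C2.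

Step 5
Reactants: 10 11-hydroxyeudesma-1,4,6-trien-3-one
Product: 11 7α-bromo-6β,11-dihydroxyeudesma-1,4-dien-3-one
Conditions: NBS, acetone/H2O, HClO4 (cat.), 0 °C, dark
Reagents that add atoms: N-bromosuccinimide, O=C1CCC(=O)N1Br; water, O
Why: Bromohydrin formation under the trans-diaxial rule: the bromonium ion should form on the α face of the γ,δ-alkene (the only electron-rich one), anti to the axial 10β-methyl, and water should open it axially at the secondary allylic C6 from the β face, as with steroidal 4,6-dien-3-ones and 5-enes, setting 6β-OH and 7α-Br with the side chain equatorial.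

Step 6
Reactants: 11 7α-bromo-6β,11-dihydroxyeudesma-1,4-dien-3-one
Product: 14 6β,11-dihydroxyeudesma-1,4,7-trien-3-one, via bis-silyl bromide 12 (not isolated), via bis-silyl triene 13 (not isolated)
Conditions: TMSCl, imidazole, CH2Cl2, rt; DBU, PhMe, 80 °C; citric acid, MeOH, rt
Reagents that add atoms: none
Why: E2 elimination after transient silylation, which blocks epoxide closure by the 6β-oxygen: the axial 7α-bromide has a single antiperiplanar hydrogen, the axial 8β-H, so DBU should give the 7,8-alkene regiospecifically, and mild acidic methanolysis then frees both hydroxyls without touching C6.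

Step 7
Reactants: 14 6β,11-dihydroxyeudesma-1,4,7-trien-3-one
Product: 15 7β,8β-epoxy-6β,11-dihydroxyeudesma-1,4-dien-3-one
Conditions: VO(acac)2 (cat.), t-BuOOH, CH2Cl2, 0 °C
Reagents that add atoms: tert-butyl hydroperoxide, CC(C)(C)OO
Why: Hydroxyl-directed vanadium-catalysed epoxidation: the pseudoaxial 6β allylic alcohol binds the vanadium peroxide and delivers oxygen to the syn (β) face of the 7,8-alkene, the only electron-rich one, setting the 7β,8β-epoxide despite the 10β-methyl.

Step 8
Reactants: 15 7β,8β-epoxy-6β,11-dihydroxyeudesma-1,4-dien-3-one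
Product: 16 6β-(tert-butyldimethylsilyloxy)-7β,8β-epoxy-11-hydroxyeudesma-1,4-dien-3-one
Conditions: TBSOTf, 2,6-lutidine, CH2Cl2, −78 °C
Reagents that add atoms: tert-butyldimethylsilyl triflate, CC(C)(C)[Si](C)(C)OS(=O)(=O)C(F)(F)F
Why: Silyl triflate etherification should take the secondary 6β-hydroxyl in preference to the far more hindered tertiary C11 carbinol, and low temperature with a hindered base keeps the epoxide intact.

Step 9
Reactants: 16 6β-(tert-butyldimethylsilyloxy)-7β,8β-epoxy-11-hydroxyeudesma-1,4-dien-3-one
Product: 17 11-acetoxy-6β-(tert-butyldimethylsilyloxy)-7β,8β-epoxyeudesma-1,4-dien-3-one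
Conditions: Ac2O, DMAP, Et3N, CH2Cl2, 40 °C
Reagents that add atoms: acetic anhydride, CC(=O)OC(C)=O
Why: DMAP-catalysed acetylation of a tertiary alcohol is slow but standard with excess anhydride, and no other free hydroxyl competes; acetylating before C8–OH exists avoids a free 1,3-related hydroxyl under basic conditions.

Step 10
Reactants: 17 11-acetoxy-6β-(tert-butyldimethylsilyloxy)-7β,8β-epoxyeudesma-1,4-dien-3-one
Product: 18 11-acetoxy-6β-(tert-butyldimethylsilyloxy)-8β-hydroxy-7αH-eudesma-1,4-dien-3-one
Conditions: Cp2TiCl2, Mn, THF, rt; then 17, 1,4-cyclohexadiene, rt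
Reagents that add atoms: none
Why: Titanocene-mediated reductive epoxide opening: Cp2TiCl (trivalent titanium) should cleave the C7–O bond homolytically to the tertiary C7 radical and leave the 8β-oxygen in place, and hydrogen-atom transfer from 1,4-cyclohexadiene should come from the α face because the β face is flanked by the axial 6β-silyloxy and 8β-titanoxy groups, setting 7αH (side chain β, equatorial) and 8β-OH.

Step 11
Reactants: 18 11-acetoxy-6β-(tert-butyldimethylsilyloxy)-8β-hydroxy-7αH-eudesma-1,4-dien-3-one
Product: 19 11-acetoxy-6β-(tert-butyldimethylsilyloxy)-8β-(triethylsilyloxy)eudesma-1,4-dien-3-one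
Conditions: TESOTf, 2,6-lutidine, CH2Cl2, −78 to 0 °C
Reagents that add atoms: triethylsilyl triflate, CC[Si](CC)(CC)OS(=O)(=O)C(F)(F)F
Why: Silyl triflate etherification of the only free hydroxyl under non-nucleophilic conditions that do not promote 1,3-acetyl migration gives the dienone with orthogonal silyl ethers (triethylsilyl at O8 more labile than tert-butyldimethylsilyl at O6).

Step 12
Reactants: 19 11-acetoxy-6β-(tert-butyldimethylsilyloxy)-8β-(triethylsilyloxy)eudesma-1,4-dien-3-one
Product: 20 10α,11-diacetoxy-6β-(tert-butyldimethylsilyloxy)-8β-(triethylsilyloxy)-1αH-guai-4-en-3-one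
Conditions: hν (medium-pressure Hg lamp, Pyrex), anhydrous AcOH, degassed, 15 °C
Reagents that add atoms: acetic acid, CC(=O)O
Why: Excitation of the cross-conjugated dienone leads to β,β′-bonding between C1 and C5 and gives the bicyclo[3.1.0]hexanone zwitterion with C10 as the cyclopropane apex. Protonation by acetic acid gives a hydroxyallyl cation whose charge is best carried at the methyl-bearing C4, so the adjacent cyclopropane bond C5–C10 opens while acetic acid captures C10, and tautomerisation gives the cyclopentenone; the closest known reaction is the photorearrangement of santonin in acetic acid to O-acetylisophotosantonic lactone. The five-membered ring is closed by the transannular C1–C5 bonding (a 3-exo-type closure onto the oxyallyl system whose new bond ends as the ring fusion), and the seven-membered ring arises by ring expansion when C5–C10 breaks, not by a separate closure. C1 is set by topology, since ring B must stay cis-fused on the cyclopropane and the C1–C5 bond can therefore form only on the face of ring A opposite the 10β-methyl, leaving H-1 α; C10 is set by backside attack of acetic acid on the breaking C5–C10 bond (inversion), giving 10α-OAc with the methyl β. The step needs C5–C10 cleavage in preference to the lumiketone shift or C1–C10 opening, which the protic medium and the C4 methyl secure, and it must leave C6, C7 and C8 alone, which holds because they lie outside the chromophore.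

Step 13
Reactants: 20 10α,11-diacetoxy-6β-(tert-butyldimethylsilyloxy)-8β-(triethylsilyloxy)-1αH-guai-4-en-3-one
Product: 21 11-acetoxy-6β-(tert-butyldimethylsilyloxy)-8β-(triethylsilyloxy)guaia-1(10),4-dien-3-one
Conditions: DBU, PhMe, 70 °C
Reagents that add atoms: none
Why: Vinylogous E1cB elimination: DBU removes the γ-proton at C1 and the extended enolate expels the C10 acetate, which should give only the conjugated 1(10),4-dienone, whereas H-6 is held in the enone plane by allylic strain and is not acidic; the C1 and C10 stereocenters are deliberately erased.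

Step 14
Reactants: 21 11-acetoxy-6β-(tert-butyldimethylsilyloxy)-8β-(triethylsilyloxy)guaia-1(10),4-dien-3-one
Product: 23 11-acetoxy-1α-hydroxy-6β-(tert-butyldimethylsilyloxy)-8β-(triethylsilyloxy)-10αH-guai-4-en-3-one, via hydroperoxide 22 (not isolated)
Conditions: Mn(dpm)3 (cat.), PhSiH3, O2 (1 atm), i-PrOH/CH2Cl2, 0 °C; then PPh3
Reagents that add atoms: dioxygen, O=O
Why: Proposed new method: hydrogen-atom transfer from the manganese hydride to the linear dienone should occur at the δ-terminus C10 because this gives the radical delocalised over C1, C4 and oxygen, and O2 should add at the γ-carbon C1 so that the tetrasubstituted enone is kept, with both H and O2 arriving on the α face opposite the 6β-, 7β- and 8β-substituents (10αH, 1α-OOH, reduced to 1α-OH by PPh3); the closest known reactions are the Mukaiyama hydration of alkenes and the manganese-catalysed α-hydroxylation of enones with silane and O2.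

Step 15
Reactants: 23 11-acetoxy-1α-hydroxy-6β-(tert-butyldimethylsilyloxy)-8β-(triethylsilyloxy)-10αH-guai-4-en-3-one
Product: 24 11-acetoxy-1α,8β-dihydroxy-6β-(tert-butyldimethylsilyloxy)-10αH-guai-4-en-3-one
Conditions: HF·pyridine, pyridine, THF, 0 °C
Reagents that add atoms: none
Why: Buffered fluoride desilylation distinguishes the silyl ethers by size and hindrance, removing the triethylsilyl group at O8 while the tert-butyldimethylsilyl ether at the peri-hindered C6 and the tertiary acetate survive, and the non-basic medium avoids acetyl migration from O11 to O8.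

Step 16
Reactants: 24 11-acetoxy-1α,8β-dihydroxy-6β-(tert-butyldimethylsilyloxy)-10αH-guai-4-en-3-one
Product: 25 11-acetoxy-8β-angeloyloxy-1α-hydroxy-6β-(tert-butyldimethylsilyloxy)-10αH-guai-4-en-3-one
Conditions: angelic acid, 2,4,6-trichlorobenzoyl chloride, Et3N, PhMe, rt; then 24, 80 °C
Reagents that add atoms: angelic acid, C/C=C(/C)C(=O)O
Why: Yamaguchi esterification through the preformed mixed anhydride is the standard way to install an angelate without Z-to-E isomerisation and should acylate the secondary 8β-OH only, the tertiary 1α-OH being too hindered.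

Step 17
Reactants: 25 11-acetoxy-8β-angeloyloxy-1α-hydroxy-6β-(tert-butyldimethylsilyloxy)-10αH-guai-4-en-3-one
Product: 26 11-acetoxy-8β-angeloyloxy-1α,6β-dihydroxy-10αH-guai-4-en-3-one (target, CNP0273287.1)
Conditions: HF·pyridine, THF, rt
Reagents that add atoms: none
Why: Fluoride desilylation under acidic conditions removes the last silyl group without hydrolysing or migrating the angelate and acetate esters and without ionising the tertiary alcohol.

**Compound list**

1 | (+)-dihydrocarvone, (2R,5R)-2-methyl-5-(prop-1-en-2-yl)cyclohexanone | C[C@@H]1CC[C@@H](C(C)=C)CC1=O | starting material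
2 | ethyl vinyl ketone (pent-1-en-3-one) | CCC(=O)C=C | starting material
3 | (R)-1-phenylethylamine | C[C@@H](N)c1ccccc1 | starting material
4 | N-[(R)-1-phenylethyl] imine of 1 | C[C@@H]1CC[C@@H](C(C)=C)CC1=N[C@H](C)c1ccccc1 | intermediate
5 | N-[(R)-1-phenylethyl] imine of (2S,5R)-2-methyl-2-(3-oxopentyl)-5-(prop-1-en-2-yl)cyclohexanone | CCC(=O)CC[C@]1(C)CC[C@@H](C(C)=C)CC1=N[C@H](C)c1ccccc1 | intermediate
6 | (2S,5R)-2-methyl-2-(3-oxopentyl)-5-(prop-1-en-2-yl)cyclohexanone | CCC(=O)CC[C@]1(C)CC[C@@H](C(C)=C)CC1=O | intermediate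
7 | (+)-α-cyperone, eudesma-4,11-dien-3-one (7β side chain, 10β-methyl) | O=C1CC[C@]2(C)CC[C@@H](C(C)=C)CC2=C1C | intermediate
8 | (+)-carissone, 11-hydroxyeudesm-4-en-3-one | O=C1CC[C@]2(C)CC[C@@H](C(C)(C)O)CC2=C1C | intermediate
9 | 11-hydroxyeudesma-4,6-dien-3-one | O=C1CC[C@]2(C)CCC(C(C)(C)O)=CC2=C1C | intermediate
10 | 11-hydroxyeudesma-1,4,6-trien-3-one | O=C1C=C[C@]2(C)CCC(C(C)(C)O)=CC2=C1C | intermediate
11 | 7α-bromo-6β,11-dihydroxyeudesma-1,4-dien-3-one | O=C1C=C[C@]2(C)CC[C@@](Br)(C(C)(C)O)[C@@H](O)C2=C1C | intermediate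
12 | 7α-bromo-6β,11-bis(trimethylsilyloxy)eudesma-1,4-dien-3-one | O=C1C=C[C@]2(C)CC[C@@](Br)(C(C)(C)O[Si](C)(C)C)[C@@H](O[Si](C)(C)C)C2=C1C | intermediate
13 | 6β,11-bis(trimethylsilyloxy)eudesma-1,4,7-trien-3-one | O=C1C=C[C@]2(C)CC=C(C(C)(C)O[Si](C)(C)C)[C@@H](O[Si](C)(C)C)C2=C1C | intermediate
14 | 6β,11-dihydroxyeudesma-1,4,7-trien-3-one | O=C1C=C[C@]2(C)CC=C(C(C)(C)O)[C@@H](O)C2=C1C | intermediate
15 | 7β,8β-epoxy-6β,11-dihydroxyeudesma-1,4-dien-3-one | O=C1C=C[C@]2(C)C[C@H]3O[C@@]3(C(C)(C)O)[C@@H](O)C2=C1C | intermediate
16 | 6β-(tert-butyldimethylsilyloxy)-7β,8β-epoxy-11-hydroxyeudesma-1,4-dien-3-one | O=C1C=C[C@]2(C)C[C@H]3O[C@@]3(C(C)(C)O)[C@@H](O[Si](C)(C)C(C)(C)C)C2=C1C | intermediate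
17 | 11-acetoxy-6β-(tert-butyldimethylsilyloxy)-7β,8β-epoxyeudesma-1,4-dien-3-one | O=C1C=C[C@]2(C)C[C@H]3O[C@@]3(C(C)(C)OC(C)=O)[C@@H](O[Si](C)(C)C(C)(C)C)C2=C1C | intermediate
18 | 11-acetoxy-6β-(tert-butyldimethylsilyloxy)-8β-hydroxy-7αH-eudesma-1,4-dien-3-one | O=C1C=C[C@]2(C)C[C@@H](O)[C@@H](C(C)(C)OC(C)=O)[C@@H](O[Si](C)(C)C(C)(C)C)C2=C1C | intermediate
19 | 11-acetoxy-6β-(tert-butyldimethylsilyloxy)-8β-(triethylsilyloxy)eudesma-1,4-dien-3-one (key-step precursor) | O=C1C=C[C@]2(C)C[C@@H](O[Si](CC)(CC)CC)[C@@H](C(C)(C)OC(C)=O)[C@@H](O[Si](C)(C)C(C)(C)C)C2=C1C | intermediate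
20 | 10α,11-diacetoxy-6β-(tert-butyldimethylsilyloxy)-8β-(triethylsilyloxy)-1αH-guai-4-en-3-one (key-step product) | CC[Si](CC)(CC)O[C@@H]1C[C@@](C)(OC(C)=O)[C@@H]2CC(=O)C(C)=C2[C@H](O[Si](C)(C)C(C)(C)C)[C@@H]1C(C)(C)OC(C)=O | intermediate
21 | 11-acetoxy-6β-(tert-butyldimethylsilyloxy)-8β-(triethylsilyloxy)guaia-1(10),4-dien-3-one | CC[Si](CC)(CC)O[C@@H]1CC(C)=C2CC(=O)C(C)=C2[C@H](O[Si](C)(C)C(C)(C)C)[C@@H]1C(C)(C)OC(C)=O | intermediate
22 | 11-acetoxy-1α-hydroperoxy-6β-(tert-butyldimethylsilyloxy)-8β-(triethylsilyloxy)-10αH-guai-4-en-3-one | CC[Si](CC)(CC)O[C@@H]1C[C@H](C)[C@]2(OO)CC(=O)C(C)=C2[C@H](O[Si](C)(C)C(C)(C)C)[C@@H]1C(C)(C)OC(C)=O | intermediate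
23 | 11-acetoxy-1α-hydroxy-6β-(tert-butyldimethylsilyloxy)-8β-(triethylsilyloxy)-10αH-guai-4-en-3-one | CC[Si](CC)(CC)O[C@@H]1C[C@H](C)[C@]2(O)CC(=O)C(C)=C2[C@H](O[Si](C)(C)C(C)(C)C)[C@@H]1C(C)(C)OC(C)=O | intermediate
24 | 11-acetoxy-1α,8β-dihydroxy-6β-(tert-butyldimethylsilyloxy)-10αH-guai-4-en-3-one | O[C@@H]1C[C@H](C)[C@]2(O)CC(=O)C(C)=C2[C@H](O[Si](C)(C)C(C)(C)C)[C@@H]1C(C)(C)OC(C)=O | intermediate
25 | 11-acetoxy-8β-angeloyloxy-1α-hydroxy-6β-(tert-butyldimethylsilyloxy)-10αH-guai-4-en-3-one | C/C=C(/C)C(=O)O[C@@H]1C[C@H](C)[C@]2(O)CC(=O)C(C)=C2[C@H](O[Si](C)(C)C(C)(C)C)[C@@H]1C(C)(C)OC(C)=O | intermediate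
26 | 11-acetoxy-8β-angeloyloxy-1α,6β-dihydroxy-10αH-guai-4-en-3-one (CNP0273287.1) | C/C=C(/C)C(=O)O[C@@H]1C[C@H](C)[C@]2(O)CC(=O)C(C)=C2[C@H](O)[C@@H]1C(C)(C)OC(C)=O | target

**Step count and risks**

Total step count: 17. Longest linear sequence: 17 steps (1 to 26; the route is fully linear).

Steps most likely to fail:

Step 14 (bears the label). The hydrogen-atom transfer may be followed by reduction of the delocalised radical instead of oxygen capture, oxygen may be taken up at C4, or delivery of H to C10 and of O2 to C1 may not be clean on the α face. The fallback uses known chemistry and sets out from 21. Hydrogenation of the γ,δ-double bond of the linear dienone (H2, Pd/C, EtOAc), with cis addition from the open α face, should give 11-acetoxy-6β-(tert-butyldimethylsilyloxy)-8β-(triethylsilyloxy)-1αH,10αH-guai-4-en-3-one F1. Soft enolisation (TMSOTf, Et3N) towards C1 gives the linear silyl dienol ether 11-acetoxy-6β-(tert-butyldimethylsilyloxy)-8β-(triethylsilyloxy)-3-(trimethylsilyloxy)-10αH-guaia-1(5),3-diene F2. A vinylogous Rubottom oxidation with dimethyldioxirane at the γ-carbon C1, again from the α face, followed by mild aqueous work-up, comes back to the route at 23.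

Step 12 (key step). The excited dienone may drain into the lumiketone channel in this congested 6β-silyloxy substrate, or the C8 triethylsilyl ether may be lost in the acidic medium and the freed hydroxyl may then take up the neighbouring acetyl group. The fallback changes the order of protection and rearrangement and sets out from 18. The hydroxy dienone, which carries no acid-labile ether at O8, is irradiated in acetic acid to give 10α,11-diacetoxy-8β-hydroxy-6β-(tert-butyldimethylsilyloxy)-1αH-guai-4-en-3-one F3. This is silylated afterwards (TESOTf, 2,6-lutidine, −78 °C) and comes back to the route at 20.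

Step 6. Base may remove the C6 proton of the product and move the new alkene into conjugation, or incomplete silylation may let the 6β-oxygen close the 6β,7β-epoxide instead of elimination. The fallback replaces the base-induced anti-elimination by a neutral syn-elimination and sets out from 10. Hydroxyselenation (N-(phenylseleno)phthalimide, H2O, cat. camphorsulfonic acid, CH2Cl2) should add selenium to C7 (α) and hydroxyl to C6 (β), giving 6β,11-dihydroxy-7α-(phenylselanyl)eudesma-1,4-dien-3-one F4. Oxidation with H2O2 gives 6β,11-dihydroxy-7α-(phenylseleninyl)eudesma-1,4-dien-3-one F5, whose selenoxide syn-elimination can take only a C8 hydrogen (elimination away from the carbinol carbon), and comes back to the route at 14.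

Further compounds
F1 | step 14 | 11-acetoxy-6β-(tert-butyldimethylsilyloxy)-8β-(triethylsilyloxy)-1αH,10αH-guai-4-en-3-one | CC[Si](CC)(CC)O[C@@H]1C[C@H](C)[C@@H]2CC(=O)C(C)=C2[C@H](O[Si](C)(C)C(C)(C)C)[C@@H]1C(C)(C)OC(C)=O
F2 | step 14 | 11-acetoxy-6β-(tert-butyldimethylsilyloxy)-8β-(triethylsilyloxy)-3-(trimethylsilyloxy)-10αH-guaia-1(5),3-diene | CC[Si](CC)(CC)O[C@@H]1C[C@H](C)C2CC(O[Si](C)(C)C)=C(C)C=2[C@H](O[Si](C)(C)C(C)(C)C)[C@@H]1C(C)(C)OC(C)=O
F3 | step 12 | 10α,11-diacetoxy-8β-hydroxy-6β-(tert-butyldimethylsilyloxy)-1αH-guai-4-en-3-one | O[C@@H]1C[C@@](C)(OC(C)=O)[C@@H]2CC(=O)C(C)=C2[C@H](O[Si](C)(C)C(C)(C)C)[C@@H]1C(C)(C)OC(C)=O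
F4 | step 6 | 6β,11-dihydroxy-7α-(phenylselanyl)eudesma-1,4-dien-3-one | O=C1C=C[C@]2(C)CC[C@@]([Se]c3ccccc3)(C(C)(C)O)[C@@H](O)C2=C1C
F5 | step 6 | 6β,11-dihydroxy-7α-(phenylseleninyl)eudesma-1,4-dien-3-one | O=C1C=C[C@]2(C)CC[C@@]([Se](=O)c3ccccc3)(C(C)(C)O)[C@@H](O)C2=C1C
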